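**Assumptions:** The target is achiral (a planar isoflavone with no stereocentre), so there is no enantiomer to control. 2-(2,4,5-Trimethoxyphenyl)acetic acid is taken as a catalogue building block.

**Retrosynthetic overview**
- The target is 6-hydroxy-7-methoxy-3-(2,4,5-trimethoxyphenyl)chromen-4-one; remove C-2 (O1–C2 and C2–C3 bonds) to give a 2-hydroxydeoxybenzoin plus a one-carbon formyl equivalent (DMF-DMA).
- Cut the aryl–C(=O) bond of the deoxybenzoin to give methoxyhydroquinone plus 2,4,5-trimethoxyphenylacetic acid (Friedel–Crafts acylation).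
- Both benzene rings are bought; the only ring formed is the pyran-4-one, and it is formed last.

**Route**

Step 1
Reactants: 1 2-methoxybenzene-1,4-diol (methoxyhydroquinone); 2 2-(2,4,5-trimethoxyphenyl)acetic acid
Product: 3 1-(2,5-dihydroxy-4-methoxyphenyl)-2-(2,4,5-trimethoxyphenyl)ethan-1-one
Conditions: BF3·OEt2 (neat, as solvent), 85 °C, Ar, 2 h; then aq. NaOAc
Reagents that add atoms: none
Why: BF3-promoted Friedel–Crafts C-acylation of the phenol by the free acid goes to the only ring position activated by both an ortho OH and a para OMe (C-5 of methoxyhydroquinone), and the resulting hydrogen-bonded ortho-hydroxy ketone is deactivated towards a second acylation; no stereocentre is formed.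

Step 2
Reactants: 3 1-(2,5-dihydroxy-4-methoxyphenyl)-2-(2,4,5-trimethoxyphenyl)ethan-1-one
Product: 5 6-hydroxy-7-methoxy-3-(2,4,5-trimethoxyphenyl)-4H-chromen-4-one (target), via enaminone 4 (not isolated)
Conditions: Me2NCH(OMe)2 (1.5 equiv), THF, 65 °C, 3 h; then 1 M HCl, rt
Reagents that add atoms: N,N-dimethylformamide dimethyl acetal, COC(OC)N(C)C
Why: The doubly activated benzylic CH2 condenses with DMF-DMA to the enaminone, whose ortho phenol adds in conjugate fashion and expels dimethylamine (deoxybenzoin isoflavone synthesis by enaminone formation and addition–elimination cyclisation); the non-chelated 5-OH is not methylated at this temperature and reagent loading, and no stereocentre is formed.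

**Compound list**
1 | 2-methoxybenzene-1,4-diol (methoxyhydroquinone) | COc1cc(O)ccc1O | starting material
2 | 2-(2,4,5-trimethoxyphenyl)acetic acid | COc1cc(OC)c(CC(=O)O)cc1OC | starting material
3 | 1-(2,5-dihydroxy-4-methoxyphenyl)-2-(2,4,5-trimethoxyphenyl)ethan-1-one | COc1cc(O)c(C(=O)Cc2cc(OC)c(OC)cc2OC)cc1O | intermediate
4 | 3-(dimethylamino)-1-(2,5-dihydroxy-4-methoxyphenyl)-2-(2,4,5-trimethoxyphenyl)prop-2-en-1-one (enaminone; C=C geometry not controlled, both isomers cyclise) | CN(C)C=C(C(=O)c1cc(O)c(OC)cc1O)c1cc(OC)c(OC)cc1OC | intermediate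
5 | 6-hydroxy-7-methoxy-3-(2,4,5-trimethoxyphenyl)-4H-chromen-4-one | COc1cc2occ(-c3cc(OC)c(OC)cc3OC)c(=O)c2cc1O | target

**Totals**
Total step count: 2. Longest linear sequence: 2.

**Steps most likely to fail** (the route has only two steps, so both are given, riskier first)

Step 1 is the riskier one. The hydroquinone can oxidise in air, and the electron-rich trimethoxyphenyl ring of the acid can itself be acylated or decompose in hot BF3·OEt2. The fallback drops the deoxybenzoin disconnection and attaches the B-ring by Suzuki coupling; it sets out from 1 and comes back to the route at 5. Compound 1 is acetylated with acetic acid in BF3·OEt2 at 90 °C to give 1-(2,5-dihydroxy-4-methoxyphenyl)ethan-1-one F1. Heating this with DMF-DMA in toluene gives (E)-3-(dimethylamino)-1-(2,5-dihydroxy-4-methoxyphenyl)prop-2-en-1-one F2. Iodine in CHCl3 at rt cyclises and iodinates it to 6-hydroxy-3-iodo-7-methoxy-4H-chromen-4-one F3. Suzuki–Miyaura coupling with commercial 2,4,5-trimethoxyphenylboronic acid (Pd(dppf)Cl2, Na2CO3, dioxane/H2O, 80 °C) then gives 5 directly.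

Step 2 can fail through partial O-methylation of the free 6-OH precursor by DMF-DMA, or through incomplete ring closure of the enaminone. The fallback uses the ethoxalyl chloride (oxalate) isoflavone synthesis, with a different one-carbon source and a decarboxylation; it sets out from 3 and comes back at 5. Compound 3 is treated with excess ethyl chlorooxoacetate in pyridine (0 °C to rt). This acylates both phenols and closes the ring by intramolecular condensation onto the benzylic CH2, giving ethyl 6-[(2-ethoxy-2-oxoacetyl)oxy]-7-methoxy-4-oxo-3-(2,4,5-trimethoxyphenyl)-4H-chromene-2-carboxylate F4. Saponification (aq. NaOH, acetone, then HCl) removes both esters to give 6-hydroxy-7-methoxy-4-oxo-3-(2,4,5-trimethoxyphenyl)-4H-chromene-2-carboxylic acid F5. Thermal decarboxylation (Cu powder, quinoline, 200 °C) gives 5.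

**Further compounds**
F1 | step 1 | 1-(2,5-dihydroxy-4-methoxyphenyl)ethan-1-one | COc1cc(O)c(C(C)=O)cc1O
F2 | step 1 | (E)-3-(dimethylamino)-1-(2,5-dihydroxy-4-methoxyphenyl)prop-2-en-1-one | CN(C)/C=C/C(=O)c1cc(O)c(OC)cc1O
F3 | step 1 | 6-hydroxy-3-iodo-7-methoxy-4H-chromen-4-one | COc1cc2occ(I)c(=O)c2cc1O
F4 | step 2 | ethyl 6-[(2-ethoxy-2-oxoacetyl)oxy]-7-methoxy-4-oxo-3-(2,4,5-trimethoxyphenyl)-4H-chromene-2-carboxylate | CCOC(=O)C(=O)Oc1cc2c(cc1OC)oc(C(=O)OCC)c(-c1cc(OC)c(OC)cc1OC)c2=O
F5 | step 2 | 6-hydroxy-7-methoxy-4-oxo-3-(2,4,5-trimethoxyphenyl)-4H-chromene-2-carboxylic acid | O=C(O)c1oc2cc(OC)c(O)cc2c(=O)c1-c1cc(OC)c(OC)cc1OC
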